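The data are simulated for an exercise; noise was put on by code.

Early readings already fall short of the charge: at 1.50 h the midnight run misses 10.4 % of its starting material.

| setting | midnight | winter | flask |
|---|---|---|---|
| starting material | 0.14 M | 0.22 M | 0.10 M |
| fresh partner | 1.8 equiv | 1.8 equiv | 1.80 equiv |
| coupling partner | 2.5 equiv | 2.5 equiv | 2.50 equiv |
| protic impurity | 0.030 M | 0.030 M | 0.0300 M |
| remark | run made earlier | run made earlier |  |
| time |  |  | 40 h |

| run | time / h | open intermediate / % | product / % | starting material / % |
|---|---|---|---|---|
| midnight | 1.50 | 18.4 | 1.4 | 69.8 |
| midnight | 4.00 | 28.2 | 8.9 | 47.3 |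
| midnight | 12.0 | 18.7 | 38.8 | 22.5 |
| midnight | 30.0 | 8.8 | 61.0 | 10.2 |
| winter | 1.50 | 25.2 | 2.4 | 64.7 |
| winter | 4.00 | 28.7 | 19.3 | 40.3 |
| winter | 12.0 | 12.1 | 57.0 | 17.9 |
| winter | 30.0 | 4.7 | 71.5 | 8.7 |

(readings scatter by 0.5 percentage points)

- the numbers in the tables scatter by 0.5 percentage points (one standard deviation)

- time up to 40 h at which open intermediate stands highest
- the amount of open intermediate, in percent of the starting material charged, at that time

By 30.0 h the gap is 20.0 % in the midnight run and 15.1 % in the winter run, that is 0.0280 M and 0.0332 M, close to the 0.030 M of protic impurity charged to each. We therefore read protic impurity as the limiting reagent of this loss and fold the charges into one number. The flask's 30.0 % is its quench share, protic impurity charged over starting material charged; midnight has 21.4 % and winter 13.6 %.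

Dividing the highest open intermediate readings by what the share leaves gives 35.9 % for midnight and 33.2 % for winter. With 70.0 % left in the flask, midnight's value puts its open intermediate peak near 25.1 %. One number is not quite enough: the two values differ by 2.7 percentage points on readings scattering by 0.5 points, and the share says nothing of time. For that we stretch midnight's 4.00 h by the ratio of charges, to 5.60 h.

The forecast gave 6.5 h and 25 %, taking the impurity to “destroy material stoichiometrically and early”. Open intermediate in the flask stands highest at 6.33 h, with 27.6 %.

    open intermediate + second intermediate ⇌ product (K = 97.0 /M, k = 0.0330 /M/min)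
    starting material + coupling partner → open intermediate (k = 0.00820 /M/min)
    coupling partner + fresh partner → second intermediate (k = 0.00650 /M/min)
    starting material + protic impurity → quenched substrate (k = 0.0550 /M/min)

At the start the flask uses starting material 1.2 times as fast for open intermediate as for quenched substrate. At 40.0 h quenched substrate stands at 28.7 % against the share of 30.0 %. The neighbour flask with 3.10 equiv of fresh partner has the same share, 30.0 %, so the same reckoning again gives a peak near 25.1 %; that flask holds 29.5 % quenched substrate at 40.0 h, but its highest open intermediate is 21.9 %.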